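**Strategy**

The dioxane ring of the 2,3-dihydro-1,4-benzodioxine (O1, C2 methyl-bearing, C3 aryl-bearing, O4, C4a, C5–C8, C8a) is opened at C2–C3, the bond between its two oxygenated sp3 carbons, and at O4–C4a, the aryl ether bond with a free C5–H beside it. One flask rebuilds both: an enantioenriched α-aryloxyethyllithium, released from its stannane, adds to 3,4,5-trimethoxybenzaldehyde, and the alkoxide formed is trapped by an aryne raised across C4a–C5 from an ortho chlorine. The precursor is an open-chain 1-stannylethyl ether of acetal-protected 5-chlorovanillin. C2 comes from the stannane; C3 is settled as trans during acidic acetal cleavage; a Wittig reaction then installs the enal.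

Key step: step 5

Assumption: (R)-BINAL-H reduces acetyl(tributyl)stannane to the (S)-carbinol (stannyl group in the role of the unsaturated substituent); if the sense were opposite, the (S)-reagent would be used and nothing else changes.

Remark: ring A is the benzo ring, ring B the 3,4,5-trimethoxyphenyl ring; C6 carries the side chain and C8 the methoxy group.

**Route**

Step 1
Reactants: 1 5-chlorovanillin (3-chloro-4-hydroxy-5-methoxybenzaldehyde); 2 2,2-dimethylpropane-1,3-diol (neopentyl glycol)
Product: 3 2-chloro-4-(5,5-dimethyl-1,3-dioxan-2-yl)-6-methoxyphenol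
Conditions: p-TsOH (cat.), toluene, reflux, Dean–Stark trap
Reagents that add atoms: none
Why: Acid-catalysed acetalisation with azeotropic removal of water masks the only carbonyl of ring A as a base-stable 1,3-dioxane before the organolithium chemistry and leaves the phenol free for step 4.

Step 2
Reactants: 4 tributylstannane (Bu3SnH); 5 acetaldehyde
Product: 8 acetyl(tributyl)stannane, via tributylstannyllithium 6 (not isolated), via lithium 1-(tributylstannyl)ethoxide 7 (not isolated)
Conditions: LiN(i-Pr)2 (LDA), THF, 0 °C; 5, −78 °C; 1,1'-(azodicarbonyl)dipiperidine, −78 → 0 °C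
Reagents that add atoms: none
Why: Deprotonation of 4 gives stannyl anion 6, which adds 1,2 to acetaldehyde, and lithium alkoxide 7 is dehydrogenated in the same flask by the azodicarboxamide (Oppenauer-type oxidation of a metal alkoxide) to the acylstannane.

Step 3
Reactants: 8 acetyl(tributyl)stannane
Product: 9 (1S)-1-(tributylstannyl)ethan-1-ol
Conditions: (R)-BINAL-H, Li[AlH(OEt)((R)-1,1'-bi-2-naphtholate)], THF, −78 °C; crude product used at once
Reagents that add atoms: none
Why: BINAL-H reduction, in whose six-membered hydride-transfer transition state the tributylstannyl group takes the place usually held by the unsaturated substituent, so the (R)-reagent should set the carbinol centre as (S).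

Step 4
Reactants: 3 2-chloro-4-(5,5-dimethyl-1,3-dioxan-2-yl)-6-methoxyphenol; 9 (1S)-1-(tributylstannyl)ethan-1-ol
Product: 10 tributyl{(1R)-1-[2-chloro-4-(5,5-dimethyl-1,3-dioxan-2-yl)-6-methoxyphenoxy]ethyl}stannane
Conditions: PPh3, DIAD, THF, 0 °C → rt
Reagents that add atoms: none
Why: Mitsunobu etherification, in which the phenol displaces the oxyphosphonium group by SN2 with inversion and so converts the (S)-carbinol into the (R)-aryl ether that already carries the C2 configuration of the target.

Step 5
Reactants: 10 tributyl{(1R)-1-[2-chloro-4-(5,5-dimethyl-1,3-dioxan-2-yl)-6-methoxyphenoxy]ethyl}stannane; 11 3,4,5-trimethoxybenzaldehyde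
Product: 16 2-[(2S,3RS)-8-methoxy-2-methyl-3-(3,4,5-trimethoxyphenyl)-2,3-dihydro-1,4-benzodioxin-6-yl]-5,5-dimethyl-1,3-dioxane (both C3 epimers), via α-aryloxyethyllithium 12 (not isolated), via lithium alkoxide 13 (not isolated), via aryne alkoxide 14 (not isolated), via aryllithium 15 (not isolated)
Conditions: n-BuLi (1.05 equiv), THF, −78 °C; 11, −78 °C; LiTMP (lithium 2,2,6,6-tetramethylpiperidide, 2.5 equiv), −78 → 0 °C; aq NH4Cl
Reagents that add atoms: none
Why: n-BuLi exchanges tin for lithium with retention to give the configurationally stable, methoxy-chelated organolithium 12, which adds to the only carbonyl present (11) with retention at carbon and so makes the C2–C3 bond and alkoxide 13; LiTMP then removes the ring A hydrogen flanked by chlorine and the acetal-bearing carbon, lithium chloride is lost, and the tethered alkoxide adds to aryne 14 to make the O4–C4a bond, aryl anion 15 being protonated on quench. The closest known reaction types are the addition of α-alkoxyorganolithiums made by tin–lithium exchange to aldehydes and the intramolecular capture of a benzyne by an alkoxide. The dioxane ring closes by 6-exo attack of oxygen on the aryne carbon next to the ether oxygen; a 3-alkoxyaryne by itself prefers attack at the far carbon, but that mode would need a meta-bridged seven-membered ring, so the tether dictates the site and the far carbon (C5) takes up hydrogen. C2 is controlled by the reagent (R-stannane, retention twice), whereas C3 is formed under only weak 1,2-induction from C2, so both C3 epimers are expected and are carried together into step 6, which settles this centre. The step needs tin–lithium exchange to outrun chlorine–lithium exchange and ring lithiation, which the fast exchange of α-oxygenated stannanes at −78 °C should secure, and it needs deprotonation beside chlorine rather than elsewhere, which the doubly flanked ring position and the hindered, poorly nucleophilic amide base should secure.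

Step 6
Reactants: 16 2-[(2S,3RS)-8-methoxy-2-methyl-3-(3,4,5-trimethoxyphenyl)-2,3-dihydro-1,4-benzodioxin-6-yl]-5,5-dimethyl-1,3-dioxane
Product: 17 (2S,3S)-8-methoxy-2-methyl-3-(3,4,5-trimethoxyphenyl)-2,3-dihydro-1,4-benzodioxine-6-carbaldehyde (trans)
Conditions: TFA, CH2Cl2, H2O (few equiv), 0 °C → rt; chromatography, any residual cis epimer resubmitted
Reagents that add atoms: water, O
Why: Acetal hydrolysis combined with acid-catalysed epimerisation of a benzylic ether: reversible SN1 ionisation of the C3–O4 bond (trimethoxybenzyl cation, ring A phenol as internal leaving group and nucleophile) should funnel the cis epimer to the more stable trans isomer with both substituents pseudo-equatorial, while C2 cannot ionise and keeps its configuration.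

Step 7
Reactants: 17 (2S,3S)-8-methoxy-2-methyl-3-(3,4,5-trimethoxyphenyl)-2,3-dihydro-1,4-benzodioxine-6-carbaldehyde; 18 (triphenylphosphoranylidene)acetaldehyde
Product: 19 (2E)-3-[(2S,3S)-8-methoxy-2-methyl-3-(3,4,5-trimethoxyphenyl)-2,3-dihydro-1,4-benzodioxin-6-yl]prop-2-enal
Conditions: toluene, 90 °C
Reagents that add atoms: none
Why: Wittig olefination with the stabilised formylmethylene ylide should give the (E)-enal and leaves both stereocentres untouched.

**Compound list**

1 | 5-chlorovanillin (3-chloro-4-hydroxy-5-methoxybenzaldehyde) | COc1cc(C=O)cc(Cl)c1O | starting material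
2 | 2,2-dimethylpropane-1,3-diol (neopentyl glycol) | OCC(C)(C)CO | starting material
3 | 2-chloro-4-(5,5-dimethyl-1,3-dioxan-2-yl)-6-methoxyphenol | COc1cc(C2OCC(C)(C)CO2)cc(Cl)c1O | intermediate
4 | tributylstannane | CCCC[SnH](CCCC)CCCC | starting material
5 | acetaldehyde | CC=O | starting material
6 | tributylstannyllithium | CCCC[Sn]([Li])(CCCC)CCCC | intermediate (not isolated)
7 | lithium 1-(tributylstannyl)ethoxide (racemic) | CC(O[Li])[Sn](CCCC)(CCCC)CCCC | intermediate (not isolated)
8 | acetyl(tributyl)stannane | CC(=O)[Sn](CCCC)(CCCC)CCCC | intermediate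
9 | (1S)-1-(tributylstannyl)ethan-1-ol | C[C@@H](O)[Sn](CCCC)(CCCC)CCCC | intermediate
10 | tributyl{(1R)-1-[2-chloro-4-(5,5-dimethyl-1,3-dioxan-2-yl)-6-methoxyphenoxy]ethyl}stannane | C[C@H](Oc1c(Cl)cc(C2OCC(C)(C)CO2)cc1OC)[Sn](CCCC)(CCCC)CCCC | intermediate
11 | 3,4,5-trimethoxybenzaldehyde | COc1cc(C=O)cc(OC)c1OC | starting material
12 | {(1R)-1-[2-chloro-4-(5,5-dimethyl-1,3-dioxan-2-yl)-6-methoxyphenoxy]ethyl}lithium | C[C@H](Oc1c(Cl)cc(C2OCC(C)(C)CO2)cc1OC)[Li] | intermediate (not isolated)
13 | lithium (1RS,2S)-2-[2-chloro-4-(5,5-dimethyl-1,3-dioxan-2-yl)-6-methoxyphenoxy]-1-(3,4,5-trimethoxyphenyl)propan-1-olate | C[C@H](Oc1c(Cl)cc(C2OCC(C)(C)CO2)cc1OC)C(O[Li])c1cc(OC)c(OC)c(OC)c1 | intermediate (not isolated)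
14 | lithium (1RS,2S)-2-{[4-(5,5-dimethyl-1,3-dioxan-2-yl)-6-methoxy-2,3-didehydrophenyl]oxy}-1-(3,4,5-trimethoxyphenyl)propan-1-olate (aryne) | C[C@H](OC1=C(OC)C=C(C2OCC(C)(C)CO2)C#C1)C(O[Li])c1cc(OC)c(OC)c(OC)c1 | intermediate (not isolated)
15 | [(2S,3RS)-6-(5,5-dimethyl-1,3-dioxan-2-yl)-8-methoxy-2-methyl-3-(3,4,5-trimethoxyphenyl)-2,3-dihydro-1,4-benzodioxin-5-yl]lithium | COc1cc(C2Oc3c([Li])c(C4OCC(C)(C)CO4)cc(OC)c3O[C@H]2C)cc(OC)c1OC | intermediate (not isolated)
16 | 2-[(2S,3RS)-8-methoxy-2-methyl-3-(3,4,5-trimethoxyphenyl)-2,3-dihydro-1,4-benzodioxin-6-yl]-5,5-dimethyl-1,3-dioxane (both C3 epimers) | COc1cc(C2Oc3cc(C4OCC(C)(C)CO4)cc(OC)c3O[C@H]2C)cc(OC)c1OC | intermediate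
17 | (2S,3S)-8-methoxy-2-methyl-3-(3,4,5-trimethoxyphenyl)-2,3-dihydro-1,4-benzodioxine-6-carbaldehyde | COc1cc([C@@H]2Oc3cc(C=O)cc(OC)c3O[C@H]2C)cc(OC)c1OC | intermediate
18 | (triphenylphosphoranylidene)acetaldehyde | O=CC=P(c1ccccc1)(c1ccccc1)c1ccccc1 | starting material
19 | (2E)-3-[(2S,3S)-8-methoxy-2-methyl-3-(3,4,5-trimethoxyphenyl)-2,3-dihydro-1,4-benzodioxin-6-yl]prop-2-enal | COc1cc([C@@H]2Oc3cc(/C=C/C=O)cc(OC)c3O[C@H]2C)cc(OC)c1OC | target

**Step count and risks**

Total step count: 7. Longest linear sequence: 6 (steps 2, 3, 4, 5, 6, 7); step 1 is a one-step side branch that joins at step 4.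

Steps most likely to fail:

1. Step 5. The aryne stage may stray: lithiation at other ring positions, addition of the amide base to the aryne, or α-elimination of organolithium 12 before it meets the aldehyde. Fallback: the two bond formations are separated. Starting from 10, tin–lithium exchange and addition to 11 are run as before but quenched at −78 °C, and the (1RS,2S)-2-[2-chloro-4-(5,5-dimethyl-1,3-dioxan-2-yl)-6-methoxyphenoxy]-1-(3,4,5-trimethoxyphenyl)propan-1-ol F1 is isolated. Its ring is then closed by palladium-catalysed intramolecular C–O coupling of the aryl chloride (Pd(OAc)2, 2-(di-tert-butylphosphino)-1,1'-binaphthyl, Cs2CO3, toluene, 80 °C), which returns to the route at 16.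

2. Step 6. The benzylic cation may lose a proton to an enol ether that hydrolyses with loss of ring A, or the equilibration may stall short of the trans isomer. Fallback: the benzylic configuration is fixed before ring closure and strong acid is avoided. From 10, organolithium 12 is acylated with N,3,4,5-tetramethoxy-N-methylbenzamide to give (2S)-2-[2-chloro-4-(5,5-dimethyl-1,3-dioxan-2-yl)-6-methoxyphenoxy]-1-(3,4,5-trimethoxyphenyl)propan-1-one F2. LiBH(s-Bu)3 (THF, −78 °C) reduces it under Felkin–Anh control, hydride arriving anti to the aryloxy group, to the (1S,2S)-alcohol F3. Closure with Pd(OAc)2 under the conditions above gives the trans acetal 2-[(2S,3S)-8-methoxy-2-methyl-3-(3,4,5-trimethoxyphenyl)-2,3-dihydro-1,4-benzodioxin-6-yl]-5,5-dimethyl-1,3-dioxane F4. The acetal is removed with pyridinium p-toluenesulfonate in wet acetone at 50 °C, conditions that should not ionise the benzylic ether, and the route is rejoined at 17.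

3. Step 4. The hindered phenol may couple slowly, so that the labile α-hydroxystannane eliminates, loses tin or ionises with erosion of configuration. Fallback: the methyl-bearing centre is taken from the chiral pool and no stannane is needed. Phenol 3 and methyl (R)-lactate undergo Mitsunobu coupling (PPh3, DIAD, inversion) to methyl (2S)-2-[2-chloro-4-(5,5-dimethyl-1,3-dioxan-2-yl)-6-methoxyphenoxy]propanoate F5. MeNHOMe·HCl and i-PrMgCl (THF, −20 °C) convert it into (2S)-2-[2-chloro-4-(5,5-dimethyl-1,3-dioxan-2-yl)-6-methoxyphenoxy]-N-methoxy-N-methylpropanamide F6. (3,4,5-Trimethoxyphenyl)magnesium bromide (THF, −40 → 0 °C) gives ketone F2, which is carried on as in the fallback for step 6 (alcohol F3, acetal F4, mild hydrolysis) and re-enters the route at 17.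

**Further compounds**

F1 | step 5 | (1RS,2S)-2-[2-chloro-4-(5,5-dimethyl-1,3-dioxan-2-yl)-6-methoxyphenoxy]-1-(3,4,5-trimethoxyphenyl)propan-1-ol | C[C@H](Oc1c(Cl)cc(C2OCC(C)(C)CO2)cc1OC)C(O)c1cc(OC)c(OC)c(OC)c1
F2 | step 6 | (2S)-2-[2-chloro-4-(5,5-dimethyl-1,3-dioxan-2-yl)-6-methoxyphenoxy]-1-(3,4,5-trimethoxyphenyl)propan-1-one | C[C@H](Oc1c(Cl)cc(C2OCC(C)(C)CO2)cc1OC)C(=O)c1cc(OC)c(OC)c(OC)c1
F3 | step 6 | (1S,2S)-2-[2-chloro-4-(5,5-dimethyl-1,3-dioxan-2-yl)-6-methoxyphenoxy]-1-(3,4,5-trimethoxyphenyl)propan-1-ol | C[C@H](Oc1c(Cl)cc(C2OCC(C)(C)CO2)cc1OC)[C@@H](O)c1cc(OC)c(OC)c(OC)c1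
F4 | step 6 | 2-[(2S,3S)-8-methoxy-2-methyl-3-(3,4,5-trimethoxyphenyl)-2,3-dihydro-1,4-benzodioxin-6-yl]-5,5-dimethyl-1,3-dioxane | COc1cc([C@@H]2Oc3cc(C4OCC(C)(C)CO4)cc(OC)c3O[C@H]2C)cc(OC)c1OC
F5 | step 4 | methyl (2S)-2-[2-chloro-4-(5,5-dimethyl-1,3-dioxan-2-yl)-6-methoxyphenoxy]propanoate | C[C@H](Oc1c(Cl)cc(C2OCC(C)(C)CO2)cc1OC)C(=O)OC
F6 | step 4 | (2S)-2-[2-chloro-4-(5,5-dimethyl-1,3-dioxan-2-yl)-6-methoxyphenoxy]-N-methoxy-N-methylpropanamide | C[C@H](Oc1c(Cl)cc(C2OCC(C)(C)CO2)cc1OC)C(=O)N(C)OC
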